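| flask | substrate | activator | remark | time |
|---|---|---|---|---|
| Thursday's | 27 mM | 36 mM | run made earlier |  |
| Sunday's | 80 mM | 36 mM | run made earlier |  |
| winter | 60 mM | 36.0 mM |  | 4.0 h |
| noon | 20 mM | 36.0 mM |  | 6.0 h |

| run | time / h | ring / % | substrate / % |
|---|---|---|---|
| Thursday's | 0.667 | 16 | 44 |
| Thursday's | 1.33 | 24 | 22 |
| Thursday's | 2.00 | 33 | 12 |
| Thursday's | 2.50 | 35 | 10 |
| Thursday's | 3.00 | 40 | 4 |
| Thursday's | 4.00 | 42 | 0 |
| Sunday's | 0.667 | 8 | 48 |
| Sunday's | 1.33 | 7 | 40 |
| Sunday's | 2.00 | 8 | 29 |
| Sunday's | 2.50 | 11 | 26 |
| Sunday's | 3.00 | 13 | 26 |
| Sunday's | 4.00 | 12 | 26 |

(readings scatter by 2 percentage points)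
* the winner by amount of ring, in percent of the substrate charged; "neither" if no more than 2 percentage points parts them (winter / noon / neither)
* how much ring is there at the end, in percent of the substrate charged: winter
* how much ring is there at the end, in percent of the substrate charged: noon
- the earlier runs were read with a standard deviation of 2 percentage points

I read my constants off the runs and order them from quick to slow, reckoning with s, the fraction of substrate left, and not with the ring made.

1. The split, which I take as instant. A lost part of substrate gives ring in the share h/(h+S), where S is the substrate present. While S stands well above h, the ring made is h·ln(1/s) in mM. Sunday's run thus reads h near 7.13 mM, and its stall level lies above that. Thursday's end reading refines this to h = 7.24 mM, the break-even level, the substrate level at which a lost part gives half of itself as ring. With a = h/charge, the yield is a·ln[(a+1)/(a+s)].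

2. Activation. Thursday's first reading gives a substrate half-life of 0.563 h with activator as charged.

3. Noon's decay. By its last reading, Sunday's run had lost 1.64 moles of substrate per mole of activator charged. Noon's charge ratio is 0.556, below that, so substrate is the limiting reagent. I expect noon's activator to end near 23.8 mM, and with that amount I put the half-life near 0.850 h, short against 6.0 h. So I reckon s at 0.752%, and I get 47.2%.

4. Winter's tail. The charge ratio 1.67 sits close to 1.64, so both reagents fall together and s follows 1/(1+ln(2)·t/half-life), not a halving. That gives s = 16.9% and a yield of 16.3%.

The forecast names noon, with 22% (17% to 27%) for winter and 49% (43% to 56%) for noon, holding for winter that “the activator barely suffices and the tail is slow”. My winter figure stands lower, and my noon figure slightly lower.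

The flask gives 18.8% in winter and 52.9% at noon, so noon wins.

    substrate + activator → activated form (k = 0.550 /M/min)
    substrate + activated form → side product (k = 0.740 /M/min)
    substrate + activated form → open dimer (k = 1.30 /M/min)
    activated form ⇌ ring (K = 36.0, k = 0.0320 /min)

Ring returns to activated form here, with a relaxation half-life of 0.351 h in winter, short against 4.0 h, yet winter left until 40.0 h still holds 19.4% of ring. Winter ends with s = 12.2%, and h turns that into 18.4%. The same flask charged with 100 mM of substrate ends with s = 34.8%, where h gives 6.78% and the flask holds 6.52%.

Readings and results were generated by integration for substances that don't exist; noise was put on by code.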